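**Retrosynthetic overview**

1. Bleochrin B ⇐ pentabenzyl ether 30 ⇐ diaryl ketone 28: the C6 benzylic CH2 of ring A is carried as an aroyl C=O and the five ArOH groups as benzyl ethers.
2. Ring A ⇐ [4+2] of 1,1-dimethoxy-3-silyloxy diene 12 with ynone 25. The feature used is the monomethyl resorcinol core of ring A: C1(OMe)–C2(CH2Ar)–C3(OH)–C4(CH2Ar) come from the diene, C5 (ethano chain) and C6 (aroyl, later CH2Ar) from the alkyne; bonds C4–C5 and C6–C1 are formed.
3. Diene 12 ⇐ enol silylation of acyl ketene acetal 10 ⇐ C-acylation of ketene dimethyl acetal 9 (nitrile 6 → orthoester 8 → 9) with acid chloride 4.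
4. Ynone 25 ⇐ acyl Sonogashira coupling of alkyne 23 with aroyl chloride 24; 23 ⇐ Negishi benzylation of aryl bromide 19 ⇐ propargylation of benzylic bromide 16 ⇐ 2-bromo-5-hydroxybenzaldehyde 13.
5. Ring order: ring B and the four 4-oxyphenyl rings are bought; ring A is the only ring built, in step 15.

Key step: step 15

Remark (assumption): ring A is numbered C1 (OMe), C2, C3 (OH), C4, C5 (ethano chain), C6. Compounds 5, 17, 20 and 24 are taken as purchasable. The moisture-sensitive compounds 9 and 12 are used crude.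

**Route**

Step 1
Reactants: 1 3-(4-hydroxyphenyl)propanoic acid
Product: 3 3-[4-(benzyloxy)phenyl]propanoic acid, via benzyl ester 2 (not isolated)
Conditions: BnBr (2.3 equiv), K2CO3, DMF, 60 °C; then NaOH, H2O/MeOH, 60 °C; HCl to pH 2
Reagents that add atoms: benzyl bromide, BrCc1ccccc1
Why: Williamson etherification of the phenoxide (the carboxylate is benzylated as well) followed by saponification of the benzyl ester, to which the aryl benzyl ether is inert.

Step 2
Reactants: 3 3-[4-(benzyloxy)phenyl]propanoic acid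
Product: 4 3-[4-(benzyloxy)phenyl]propanoyl chloride
Conditions: (COCl)2, cat. DMF, CH2Cl2, 0 °C to rt; evaporate, use crude
Reagents that add atoms: oxalyl chloride, ClC(=O)C(=O)Cl
Why: Standard acid chloride formation through the Vilsmeier-type chloroiminium catalyst; without a Lewis acid the arene does not cyclise onto the acyl chloride.

Step 3
Reactants: 5 3-(4-hydroxyphenyl)propanenitrile
Product: 6 3-[4-(benzyloxy)phenyl]propanenitrile
Conditions: BnBr, K2CO3, acetone, reflux
Reagents that add atoms: benzyl bromide, BrCc1ccccc1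
Why: Williamson etherification of the phenol; the nitrile is inert to carbonate.

Step 4
Reactants: 6 3-[4-(benzyloxy)phenyl]propanenitrile
Product: 8 1-(benzyloxy)-4-(3,3,3-trimethoxypropyl)benzene, via imidate hydrochloride 7 (not isolated)
Conditions: HCl (g), MeOH (1.1 equiv), Et2O/CH2Cl2, 0 °C, 2 d; evaporate; then MeOH (excess), hexane, rt, 2 d; filter, cold aq. K2CO3 wash
Reagents that add atoms: methanol, CO
Why: Pinner reaction: the nitrile gives the methyl imidate hydrochloride, whose methanolysis gives the trimethyl orthoester and ammonium chloride; aryl benzyl ethers tolerate anhydrous HCl at 0 °C.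

Step 5
Reactants: 8 1-(benzyloxy)-4-(3,3,3-trimethoxypropyl)benzene
Product: 9 1-(benzyloxy)-4-(3,3-dimethoxyprop-2-en-1-yl)benzene
Conditions: i-Pr2NEt (1.5 equiv), Me3SiOTf (1.2 equiv), CH2Cl2, −20 °C to rt; pentane, cold aq. NaOH wash; use crude
Reagents that add atoms: none
Why: Silyl-triflate-induced loss of methoxide gives the dimethoxycarbenium ion, which the hindered amine deprotonates at its only α-methylene (the orthoester counterpart of the acetal-to-enol-ether dealkoxylation), so the ketene acetal forms without a regiochemical choice.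

Step 6
Reactants: 9 1-(benzyloxy)-4-(3,3-dimethoxyprop-2-en-1-yl)benzene; 4 3-[4-(benzyloxy)phenyl]propanoyl chloride
Product: 10 2-[4-(benzyloxy)benzyl]-5-[4-(benzyloxy)phenyl]-1,1-dimethoxypent-1-en-3-one
Conditions: pyridine (1.5 equiv), CH2Cl2, 0 °C to rt; Et3N-deactivated silica
Reagents that add atoms: none
Why: C-acylation of the ketene acetal at its nucleophilic β-carbon by the acylpyridinium ion, then loss of the α-proton from the dimethoxycarbenium ion to pyridine, is the established route to β,β-dialkoxy enones; pyridine is too weak a base to convert 4 into a ketene.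

Step 7
Reactants: 10 2-[4-(benzyloxy)benzyl]-5-[4-(benzyloxy)phenyl]-1,1-dimethoxypent-1-en-3-one
Product: 12 (3Z)-{[2-[4-(benzyloxy)benzyl]-5-[4-(benzyloxy)phenyl]-1,1-dimethoxypenta-1,3-dien-3-yl]oxy}trimethylsilane, via lithium dienolate 11 (not isolated)
Conditions: LiN(i-Pr)2 (1.1 equiv), THF, −78 °C; Me3SiCl, −78 °C to rt; evaporate, pentane, filter; use crude
Reagents that add atoms: chlorotrimethylsilane, C[Si](C)(C)Cl
Why: Kinetic deprotonation at the only enolisable methylene of the vinylogous carbonate and O-silylation; the bulky branched sp2 group on the carbonyl should enforce the Z enolate (as with aryl ethyl ketones), which places C5 on the outside of the s-cis diene.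

Step 8
Reactants: 13 2-bromo-5-hydroxybenzaldehyde
Product: 14 5-(benzyloxy)-2-bromobenzaldehyde
Conditions: BnBr, K2CO3, DMF, rt
Reagents that add atoms: benzyl bromide, BrCc1ccccc1
Why: Williamson etherification of the phenol.

Step 9
Reactants: 14 5-(benzyloxy)-2-bromobenzaldehyde
Product: 15 [5-(benzyloxy)-2-bromophenyl]methanol
Conditions: NaBH4, MeOH/THF, 0 °C
Reagents that add atoms: none
Why: Borohydride reduction of the aldehyde; aryl bromide and benzyl ether are untouched.

Step 10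
Reactants: 15 [5-(benzyloxy)-2-bromophenyl]methanol
Product: 16 4-(benzyloxy)-1-bromo-2-(bromomethyl)benzene
Conditions: PBr3 (0.4 equiv), CH2Cl2, 0 °C
Reagents that add atoms: phosphorus tribromide, BrP(Br)Br
Why: SN2 displacement of the phosphite ester of a primary benzylic alcohol by bromide.

Step 11
Reactants: 16 4-(benzyloxy)-1-bromo-2-(bromomethyl)benzene; 17 1-(trimethylsilyl)propyne
Product: 19 {4-[5-(benzyloxy)-2-bromophenyl]but-1-yn-1-yl}trimethylsilane, via lithiated silylpropyne 18 (not isolated)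
Conditions: 17 (1.5 equiv), n-BuLi, THF, −78 °C; then 16, −78 to −20 °C
Reagents that add atoms: none
Why: SN2 alkylation of the silyl-stabilised propargyl anion by the benzylic bromide, the silyl group directing attack through the propargylic (not allenic) carbon; the stabilised anion does not exchange with the aryl bromide at low temperature.

Step 12
Reactants: 19 {4-[5-(benzyloxy)-2-bromophenyl]but-1-yn-1-yl}trimethylsilane; 20 4-(benzyloxy)benzyl chloride
Product: 22 (4-{5-(benzyloxy)-2-[4-(benzyloxy)benzyl]phenyl}but-1-yn-1-yl)trimethylsilane, via benzylzinc chloride 21 (not isolated)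
Conditions: 20 (1.3 equiv), Zn dust, LiCl, THF, 25 °C; then 19, Pd(OAc)2 (2 mol%), SPhos (4 mol%), THF, 25–50 °C
Reagents that add atoms: none
Why: Negishi coupling: LiCl-assisted zinc insertion into the benzylic chloride, oxidative addition of the aryl bromide to zerovalent palladium, transmetalation and reductive elimination give the diarylmethane; the silyl alkyne and benzyl ethers are tolerated.

Step 13
Reactants: 22 (4-{5-(benzyloxy)-2-[4-(benzyloxy)benzyl]phenyl}but-1-yn-1-yl)trimethylsilane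
Product: 23 4-(benzyloxy)-1-[4-(benzyloxy)benzyl]-2-(but-3-yn-1-yl)benzene
Conditions: K2CO3 (cat.), MeOH/THF, rt
Reagents that add atoms: none
Why: Methoxide-mediated protodesilylation of the alkynylsilane.

Step 14
Reactants: 23 4-(benzyloxy)-1-[4-(benzyloxy)benzyl]-2-(but-3-yn-1-yl)benzene; 24 4-(benzyloxy)benzoyl chloride
Product: 25 1-[4-(benzyloxy)phenyl]-5-{5-(benzyloxy)-2-[4-(benzyloxy)benzyl]phenyl}pent-2-yn-1-one
Conditions: PdCl2(PPh3)2 (2 mol%), CuI (4 mol%), Et3N (1.5 equiv), THF, rt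
Reagents that add atoms: none
Why: Acyl Sonogashira coupling: the aroyl chloride adds oxidatively to zerovalent palladium, the copper acetylide transmetalates and reductive elimination gives the ynone at room temperature, without decarbonylation.

Step 15
Reactants: 12 (3Z)-{[2-[4-(benzyloxy)benzyl]-5-[4-(benzyloxy)phenyl]-1,1-dimethoxypenta-1,3-dien-3-yl]oxy}trimethylsilane (2 equiv); 25 1-[4-(benzyloxy)phenyl]-5-{5-(benzyloxy)-2-[4-(benzyloxy)benzyl]phenyl}pent-2-yn-1-one
Product: 28 [3,5-bis[4-(benzyloxy)benzyl]-6-(2-{5-(benzyloxy)-2-[4-(benzyloxy)benzyl]phenyl}ethyl)-4-hydroxy-2-methoxyphenyl][4-(benzyloxy)phenyl]methanone, via cyclohexadiene cycloadduct 26 (not isolated), via aryl silyl ether 27 (not isolated)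
Conditions: PhMe, 110 °C, sealed tube; then 1 M HCl, THF, rt
Reagents that add atoms: none
Why: C4 of diene 12 (the CH terminus, pushed by the C3 silyloxy and the C1 methoxy groups) is the nucleophilic end and bonds to the ynone β-carbon carrying the ethano chain, while the acyl-bearing α-carbon bonds to the dimethoxy carbon C1, in a strongly asynchronous [4+2] cycloaddition (in the limit a Mukaiyama–Michael addition followed by closure of the allenolate onto the dimethoxycarbenium ion). The closest known reaction type is the cycloaddition of 1,1-dialkoxy-3-silyloxy dienes with acyl alkynes, which gives resorcinol monoethers after aromatisation. Ring A closes as a six-membered carbocycle through the new bonds C4–C5 and C6–C1 (in the stepwise picture a 6-exo-trig attack on the oxocarbenium carbon); 1,4-elimination of methanol from 26 aromatises it and dilute acid removes the silyl group of 27. The single stereocentre of 26 (C–H next to the silyl enol ether, racemic) disappears on aromatisation, so no stereocontrol is needed. The step needs regioselectivity, which the acyl polarisation of the alkyne and the donor pattern of the diene secure, and an accessible s-cis diene, which the Z enol ether geometry from step 7 secures by keeping C5 outside. The ketene acetal carbon can only become C1–OMe and the silyloxy carbon C3–OH, so the two oxygens are differentiated by construction.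

Step 16
Reactants: 28 [3,5-bis[4-(benzyloxy)benzyl]-6-(2-{5-(benzyloxy)-2-[4-(benzyloxy)benzyl]phenyl}ethyl)-4-hydroxy-2-methoxyphenyl][4-(benzyloxy)phenyl]methanone
Product: 29 racemic [3,5-bis[4-(benzyloxy)benzyl]-6-(2-{5-(benzyloxy)-2-[4-(benzyloxy)benzyl]phenyl}ethyl)-4-hydroxy-2-methoxyphenyl][4-(benzyloxy)phenyl]methanol
Conditions: LiAlH4 (excess), THF, 0 °C to rt; aq. potassium sodium tartrate work-up; use crude
Reagents that add atoms: none
Why: Hydride reduction of the hindered diaryl ketone by the small, strong aluminium hydride (the phenol consumes one hydride); the new carbinol centre is formed racemic and is removed in step 17.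

Step 17
Reactants: 29 racemic [3,5-bis[4-(benzyloxy)benzyl]-6-(2-{5-(benzyloxy)-2-[4-(benzyloxy)benzyl]phenyl}ethyl)-4-hydroxy-2-methoxyphenyl][4-(benzyloxy)phenyl]methanol
Product: 30 2,4,6-tris[4-(benzyloxy)benzyl]-5-(2-{5-(benzyloxy)-2-[4-(benzyloxy)benzyl]phenyl}ethyl)-3-methoxyphenol
Conditions: Et3SiH (4 equiv), CF3CO2H (4 equiv), CH2Cl2, −20 to 0 °C
Reagents that add atoms: none
Why: Ionic hydrogenation: the doubly benzylic carbinol, para to the free OH and ortho to OMe, ionises readily to a diarylmethyl cation (para-quinone methide), which excess silane reduces before the benzyl ethers are attacked by the cold, dilute acid.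

Step 18
Reactants: 30 2,4,6-tris[4-(benzyloxy)benzyl]-5-(2-{5-(benzyloxy)-2-[4-(benzyloxy)benzyl]phenyl}ethyl)-3-methoxyphenol
Product: 31 Bleochrin B
Conditions: H2 (1 atm), 10% Pd/C, EtOAc/MeOH, rt
Reagents that add atoms: none
Why: Catalytic hydrogenolysis of the five aryl benzyl ethers; the diarylmethane C–C bonds and the aryl methyl ether are stable.

**Compound list**

1 | 3-(4-hydroxyphenyl)propanoic acid | OC(=O)CCc1ccc(O)cc1 | starting material
2 | benzyl 3-[4-(benzyloxy)phenyl]propanoate | O=C(OCc1ccccc1)CCc1ccc(OCc2ccccc2)cc1 | intermediate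
3 | 3-[4-(benzyloxy)phenyl]propanoic acid | OC(=O)CCc1ccc(OCc2ccccc2)cc1 | intermediate
4 | 3-[4-(benzyloxy)phenyl]propanoyl chloride | ClC(=O)CCc1ccc(OCc2ccccc2)cc1 | intermediate
5 | 3-(4-hydroxyphenyl)propanenitrile | N#CCCc1ccc(O)cc1 | starting material
6 | 3-[4-(benzyloxy)phenyl]propanenitrile | N#CCCc1ccc(OCc2ccccc2)cc1 | intermediate
7 | methyl 3-[4-(benzyloxy)phenyl]propanimidate hydrochloride | COC(=[NH2+])CCc1ccc(OCc2ccccc2)cc1.[Cl-] | intermediate
8 | 1-(benzyloxy)-4-(3,3,3-trimethoxypropyl)benzene | COC(OC)(OC)CCc1ccc(OCc2ccccc2)cc1 | intermediate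
9 | 1-(benzyloxy)-4-(3,3-dimethoxyprop-2-en-1-yl)benzene | COC(OC)=CCc1ccc(OCc2ccccc2)cc1 | intermediate
10 | 2-[4-(benzyloxy)benzyl]-5-[4-(benzyloxy)phenyl]-1,1-dimethoxypent-1-en-3-one | COC(OC)=C(Cc1ccc(OCc2ccccc2)cc1)C(=O)CCc1ccc(OCc2ccccc2)cc1 | intermediate
11 | lithium (3Z)-2-[4-(benzyloxy)benzyl]-5-[4-(benzyloxy)phenyl]-1,1-dimethoxypenta-1,3-dien-3-olate | COC(OC)=C(Cc1ccc(OCc2ccccc2)cc1)/C([O-])=C/Cc1ccc(OCc2ccccc2)cc1.[Li+] | intermediate
12 | (3Z)-{[2-[4-(benzyloxy)benzyl]-5-[4-(benzyloxy)phenyl]-1,1-dimethoxypenta-1,3-dien-3-yl]oxy}trimethylsilane | COC(OC)=C(Cc1ccc(OCc2ccccc2)cc1)/C(O[Si](C)(C)C)=C/Cc1ccc(OCc2ccccc2)cc1 | intermediate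
13 | 2-bromo-5-hydroxybenzaldehyde | O=Cc1cc(O)ccc1Br | starting material
14 | 5-(benzyloxy)-2-bromobenzaldehyde | O=Cc1cc(OCc2ccccc2)ccc1Br | intermediate
15 | [5-(benzyloxy)-2-bromophenyl]methanol | OCc1cc(OCc2ccccc2)ccc1Br | intermediate
16 | 4-(benzyloxy)-1-bromo-2-(bromomethyl)benzene | BrCc1cc(OCc2ccccc2)ccc1Br | intermediate
17 | 1-(trimethylsilyl)propyne | CC#C[Si](C)(C)C | starting material
18 | [3-(trimethylsilyl)prop-2-yn-1-yl]lithium | [Li]CC#C[Si](C)(C)C | intermediate
19 | {4-[5-(benzyloxy)-2-bromophenyl]but-1-yn-1-yl}trimethylsilane | C[Si](C)(C)C#CCCc1cc(OCc2ccccc2)ccc1Br | intermediate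
20 | 4-(benzyloxy)benzyl chloride | ClCc1ccc(OCc2ccccc2)cc1 | starting material
21 | [4-(benzyloxy)benzyl]zinc chloride | Cl[Zn]Cc1ccc(OCc2ccccc2)cc1 | intermediate
22 | (4-{5-(benzyloxy)-2-[4-(benzyloxy)benzyl]phenyl}but-1-yn-1-yl)trimethylsilane | C[Si](C)(C)C#CCCc1cc(OCc2ccccc2)ccc1Cc1ccc(OCc2ccccc2)cc1 | intermediate
23 | 4-(benzyloxy)-1-[4-(benzyloxy)benzyl]-2-(but-3-yn-1-yl)benzene | C#CCCc1cc(OCc2ccccc2)ccc1Cc1ccc(OCc2ccccc2)cc1 | intermediate
24 | 4-(benzyloxy)benzoyl chloride | ClC(=O)c1ccc(OCc2ccccc2)cc1 | starting material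
25 | 1-[4-(benzyloxy)phenyl]-5-{5-(benzyloxy)-2-[4-(benzyloxy)benzyl]phenyl}pent-2-yn-1-one | O=C(C#CCCc1cc(OCc2ccccc2)ccc1Cc1ccc(OCc2ccccc2)cc1)c1ccc(OCc2ccccc2)cc1 | intermediate
26 | racemic [3,5-bis[4-(benzyloxy)benzyl]-2-(2-{5-(benzyloxy)-2-[4-(benzyloxy)benzyl]phenyl}ethyl)-6,6-dimethoxy-4-(trimethylsilyloxy)cyclohexa-1,4-dien-1-yl][4-(benzyloxy)phenyl]methanone | COC1(OC)C(Cc2ccc(OCc3ccccc3)cc2)=C(O[Si](C)(C)C)C(Cc2ccc(OCc3ccccc3)cc2)C(CCc2cc(OCc3ccccc3)ccc2Cc2ccc(OCc3ccccc3)cc2)=C1C(=O)c1ccc(OCc2ccccc2)cc1 | intermediate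
27 | [3,5-bis[4-(benzyloxy)benzyl]-6-(2-{5-(benzyloxy)-2-[4-(benzyloxy)benzyl]phenyl}ethyl)-2-methoxy-4-(trimethylsilyloxy)phenyl][4-(benzyloxy)phenyl]methanone | COc1c(Cc2ccc(OCc3ccccc3)cc2)c(O[Si](C)(C)C)c(Cc2ccc(OCc3ccccc3)cc2)c(CCc2cc(OCc3ccccc3)ccc2Cc2ccc(OCc3ccccc3)cc2)c1C(=O)c1ccc(OCc2ccccc2)cc1 | intermediate
28 | [3,5-bis[4-(benzyloxy)benzyl]-6-(2-{5-(benzyloxy)-2-[4-(benzyloxy)benzyl]phenyl}ethyl)-4-hydroxy-2-methoxyphenyl][4-(benzyloxy)phenyl]methanone | COc1c(Cc2ccc(OCc3ccccc3)cc2)c(O)c(Cc2ccc(OCc3ccccc3)cc2)c(CCc2cc(OCc3ccccc3)ccc2Cc2ccc(OCc3ccccc3)cc2)c1C(=O)c1ccc(OCc2ccccc2)cc1 | intermediate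
29 | racemic [3,5-bis[4-(benzyloxy)benzyl]-6-(2-{5-(benzyloxy)-2-[4-(benzyloxy)benzyl]phenyl}ethyl)-4-hydroxy-2-methoxyphenyl][4-(benzyloxy)phenyl]methanol | COc1c(Cc2ccc(OCc3ccccc3)cc2)c(O)c(Cc2ccc(OCc3ccccc3)cc2)c(CCc2cc(OCc3ccccc3)ccc2Cc2ccc(OCc3ccccc3)cc2)c1C(O)c1ccc(OCc2ccccc2)cc1 | intermediate
30 | 2,4,6-tris[4-(benzyloxy)benzyl]-5-(2-{5-(benzyloxy)-2-[4-(benzyloxy)benzyl]phenyl}ethyl)-3-methoxyphenol | COc1c(Cc2ccc(OCc3ccccc3)cc2)c(O)c(Cc2ccc(OCc3ccccc3)cc2)c(CCc2cc(OCc3ccccc3)ccc2Cc2ccc(OCc3ccccc3)cc2)c1Cc1ccc(OCc2ccccc2)cc1 | intermediate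
31 | Bleochrin B, 5-{2-[5-hydroxy-2-(4-hydroxybenzyl)phenyl]ethyl}-2,4,6-tris(4-hydroxybenzyl)-3-methoxyphenol (no stereocentres) | COc1c(Cc2ccc(O)cc2)c(O)c(Cc2ccc(O)cc2)c(CCc2cc(O)ccc2Cc2ccc(O)cc2)c1Cc1ccc(O)cc1 | target

**Step count and risks**

Total step count: 18. Longest linear sequence: 11 steps (13 to 31, steps 8–18).

Steps most likely to fail:

Step 15. The cycloaddition joins a tetrasubstituted ketene acetal terminus and an internal alkyne to a hexasubstituted ring. It may be so slow that thermal breakdown of the labile diene (silyl migration, hydrolysis by adventitious water) outruns it, or it may stall at the open-chain Michael adduct. The fallback sets out from acyl ketene acetal 10 and ynone 25 and changes the diene class and the bond mapping. Mild aqueous acid (0.1 M HCl, THF) should hydrolyse 10 to methyl 2-[4-(benzyloxy)benzyl]-5-[4-(benzyloxy)phenyl]-3-oxopentanoate F1. O-methylation of its sodium enolate (NaH, Me2SO4, DMPU/THF) should give methyl 2-[4-(benzyloxy)benzyl]-5-[4-(benzyloxy)phenyl]-3-methoxypent-2-enoate F2. γ-Deprotonation and O-silylation (LiN(i-Pr)2, Me3SiCl, THF, −78 °C) should give the mixed silyl ketene acetal {[2-[4-(benzyloxy)benzyl]-5-[4-(benzyloxy)phenyl]-1,3-dimethoxypenta-1,3-dien-1-yl]oxy}trimethylsilane F3. This more electron-rich diene, made from a robust β-keto ester, is expected to add to 25 at lower temperature with the same polarity (CH terminus to the ynone β-carbon), via the 6-methoxy-6-(trimethylsilyloxy)cyclohexa-1,4-diene cycloadduct F4. Acid collapse of its mixed ketal and tautomerisation should give the regioisomeric ketone [3,5-bis[4-(benzyloxy)benzyl]-6-(2-{5-(benzyloxy)-2-[4-(benzyloxy)benzyl]phenyl}ethyl)-2-hydroxy-4-methoxyphenyl][4-(benzyloxy)phenyl]methanone F5. In F5 the aroyl group sits on ring A C4, the silyl ketene acetal carbon has become C3–OH and the enol ether carbon C1–OMe. Because C4 and C6 carry the same 4-hydroxybenzyl group in the target, reduction of F5 with LiAlH4 to the racemic carbinol [3,5-bis[4-(benzyloxy)benzyl]-6-(2-{5-(benzyloxy)-2-[4-(benzyloxy)benzyl]phenyl}ethyl)-2-hydroxy-4-methoxyphenyl][4-(benzyloxy)phenyl]methanol F6, then Et3SiH/CF3CO2H, converges on pentabenzyl ether 30, where the route is rejoined.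

Step 6. Chloride may demethylate the dimethoxycarbenium intermediate, so that a β-keto ester forms in place of the ketene acetal, and the supply of 9 depends on the moisture-sensitive steps 4 and 5. The fallback sets out from acid chloride 4 and replaces the acylation of a substituted ketene acetal by a cross-coupling. Commercial 1,1-dimethoxyethene is acylated with 4 (pyridine, Et2O, 0 °C) to 5-[4-(benzyloxy)phenyl]-1,1-dimethoxypent-1-en-3-one F7. Its nucleophilic C2 is brominated (N-bromosuccinimide, then Et3N, CH2Cl2, −78 °C) to 5-[4-(benzyloxy)phenyl]-2-bromo-1,1-dimethoxypent-1-en-3-one F8. The C2 benzyl group is then attached by Negishi coupling of F8 with benzylzinc chloride 21 (Pd(OAc)2, SPhos, THF), which returns to 10 and makes 8 and 9 unnecessary.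

Step 17. The diarylmethyl cation (para-quinone methide) may alkylate ring B at its position ortho to the benzyloxy group in a seven-membered Friedel–Crafts closure, or the acid may begin to cleave benzyl ethers before hydride transfer. The fallback sets out from carbinol 29 and goes directly to target 31 by heterogeneous hydrogenolysis (H2, Pd/C, EtOAc/AcOH). This cleaves the doubly benzylic, para-hydroxy-activated C–OH bond together with the five benzyl ethers on the catalyst surface, with no free cation in solution and no new compound.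

**Further compounds**

F1 | step 15 | methyl 2-[4-(benzyloxy)benzyl]-5-[4-(benzyloxy)phenyl]-3-oxopentanoate (racemic) | COC(=O)C(Cc1ccc(OCc2ccccc2)cc1)C(=O)CCc1ccc(OCc2ccccc2)cc1
F2 | step 15 | methyl 2-[4-(benzyloxy)benzyl]-5-[4-(benzyloxy)phenyl]-3-methoxypent-2-enoate (alkene geometry not fixed) | COC(=O)C(Cc1ccc(OCc2ccccc2)cc1)=C(OC)CCc1ccc(OCc2ccccc2)cc1
F3 | step 15 | {[2-[4-(benzyloxy)benzyl]-5-[4-(benzyloxy)phenyl]-1,3-dimethoxypenta-1,3-dien-1-yl]oxy}trimethylsilane (geometry not fixed) | COC(O[Si](C)(C)C)=C(Cc1ccc(OCc2ccccc2)cc1)C(OC)=CCc1ccc(OCc2ccccc2)cc1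
F4 | step 15 | [3,5-bis[4-(benzyloxy)benzyl]-2-(2-{5-(benzyloxy)-2-[4-(benzyloxy)benzyl]phenyl}ethyl)-4,6-dimethoxy-6-(trimethylsilyloxy)cyclohexa-1,4-dien-1-yl][4-(benzyloxy)phenyl]methanone (mixture of stereoisomers) | COC1(O[Si](C)(C)C)C(Cc2ccc(OCc3ccccc3)cc2)=C(OC)C(Cc2ccc(OCc3ccccc3)cc2)C(CCc2cc(OCc3ccccc3)ccc2Cc2ccc(OCc3ccccc3)cc2)=C1C(=O)c1ccc(OCc2ccccc2)cc1
F5 | step 15 | [3,5-bis[4-(benzyloxy)benzyl]-6-(2-{5-(benzyloxy)-2-[4-(benzyloxy)benzyl]phenyl}ethyl)-2-hydroxy-4-methoxyphenyl][4-(benzyloxy)phenyl]methanone | COc1c(Cc2ccc(OCc3ccccc3)cc2)c(O)c(C(=O)c2ccc(OCc3ccccc3)cc2)c(CCc2cc(OCc3ccccc3)ccc2Cc2ccc(OCc3ccccc3)cc2)c1Cc1ccc(OCc2ccccc2)cc1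
F6 | step 15 | racemic [3,5-bis[4-(benzyloxy)benzyl]-6-(2-{5-(benzyloxy)-2-[4-(benzyloxy)benzyl]phenyl}ethyl)-2-hydroxy-4-methoxyphenyl][4-(benzyloxy)phenyl]methanol | COc1c(Cc2ccc(OCc3ccccc3)cc2)c(O)c(C(O)c2ccc(OCc3ccccc3)cc2)c(CCc2cc(OCc3ccccc3)ccc2Cc2ccc(OCc3ccccc3)cc2)c1Cc1ccc(OCc2ccccc2)cc1
F7 | step 6 | 5-[4-(benzyloxy)phenyl]-1,1-dimethoxypent-1-en-3-one | COC(OC)=CC(=O)CCc1ccc(OCc2ccccc2)cc1
F8 | step 6 | 5-[4-(benzyloxy)phenyl]-2-bromo-1,1-dimethoxypent-1-en-3-one | COC(OC)=C(Br)C(=O)CCc1ccc(OCc2ccccc2)cc1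
F0 | step 17 | none | none
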